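**The climb.** At 60 °C the cedar flask, the one asked about, starts with target rising 22.0 %/d between its first and third readings. Target passes substrate between 0.833 d and 1.25 d. Its last two readings average 43.0 %, and the starting line reaches that level at 1.98 d, so I read the knee there.

| flask | substrate | reagent | temperature | remark | time |
|---|---|---|---|---|---|
| cedar | 0.14 M | 3 equiv | 60 °C | the very flask that is asked about, followed so far |  |
| maple | 0.28 M | 3 equiv | 45 °C | run made earlier |  |
| flask | 0.14 M | 3.00 equiv | 60 °C |  | 5.0 d |

- cedar (time / d: target / %, substrate / %): 0.250: 5, 29; 0.833: 19, 20; 1.25: 27, 16; 2.00: 42, 11; 3.00: 44, 10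
- maple (time / d: target / %, substrate / %): 1.25: 0, 8; 2.50: 7, 8; 4.00: 12, 7; 6.00: 20, 11; 8.00: 23, 4

(each reading ± 2 percentage points)

- target that was removed still counts
- additions bring no volume worth counting

- epsilon: change nothing and wait 5.0 d more
- alpha: at 5.0 d take out 90 % of the target then present, then wait 5.0 d
- zeta: at 5.0 d raise the temperature by 25 K, then wait 5.0 d
- eta: at 5.0 d add reagent, 50.0 % of the amount charged, then wait 5.0 d

- target, in percent of the substrate first charged, at 5.0 d
- what to do for the largest gain in target; "none" if nothing gains more than 2 percentage points (epsilon / alpha / zeta / eta / none)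
- target present, with what was taken out counted in, in percent of the substrate first charged, after zeta
- target present, with what was taken out counted in, in percent of the substrate first charged, after eta

**The unseen share.** Cedar's last reading leaves 46.0 % of the charge as neither target nor substrate. I carry this unseen share, the charge less target less substrate, known as the mass-balance gap. In the cedar readings it falls from 66.0 % at 0.250 d to 47.0 % at 2.00 d, then stands still within a scatter of 2 percentage points per reading. So these readings put a knee in the gap where target has its knee, and a gain in target has to come out of that stock or out of the substrate still free.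

**My reckoning.** I commit to 43.0 % at 5.0 d. The maple run, at 45 °C and 0.28 M, still holds a gap of 73.0 % at 8.00 d, wider than cedar's. The charges differ too, but I read this as a hint that temperature moves the gap, so I pick zeta.

**The forecast.** It gives 45 % at 5.0 d, 46 % after zeta and 48 % after eta, and it picks alpha, saying: “Heating has an unknown effect on the equilibrium”. On the choice of option it differs from me.

**The flask.** Target stands at 41.2 % at 5.0 d. The best option is zeta, which gains 34 points and ends at 75.5 %, against 18 points for alpha. Eta ends at 35.4 %.

    intermediate C → target (k = 1.73 × 10⁻⁵ /s, Ea = 112 kJ/mol)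
    substrate → intermediate A (k = 7.51 × 10⁻⁶ /s, Ea = 110 kJ/mol)
    substrate + reagent ⇌ intermediate B (K = 6.50 /M, k = 3.04 × 10⁻⁴ /M/s, Ea = 86.0 kJ/mol, ΔH = −46.0 kJ/mol)
    target ⇌ isomer of the product (K = 1.84, k = 5.40 × 10⁻⁶ /s, Ea = 112 kJ/mol, ΔH = −77.0 kJ/mol)
    reagent + intermediate A ⇌ target (K = 54.0 /M, k = 5.62 × 10⁻⁵ /M/s, Ea = 63.0 kJ/mol, ΔH = 3.00 kJ/mol)
    intermediate B → intermediate C (k = 7.55 × 10⁻⁶ /s, Ea = 116 kJ/mol)
    (constants at 60 °C)

**The stock named.** The flask's gap stands at 51.2 % at 2.50 d and at 57.4 % at 5.00 d, and by then isomer of the product holds 49.2 % of the charge. That isomer is the main reason target stays low: with the conversion of target into isomer removed, both ways, the same flask has 87.9 % at 5.0 d instead of 41.2 %. A repeat held at 85 °C from the start has a narrower gap at 5.00 d, 24.5 %, with target at 75.5 % and isomer of the product at 20.0 %.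

The readings were generated by integration with made-up constants; the scatter is artificial.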